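**Retrosynthetic overview**
1. Target 13 comes from octa-O-benzyl ether 12 by global hydrogenolysis.
2. 12 is cut at the interflavan C4–C8 bond into the (2S)-flavan-4-ol 8 (C4 electrophile) and penta-O-benzyl-epigallocatechin 10 (C8 nucleophile); the lower rings and stereocentres are taken from natural epigallocatechin.
3. 8 comes from racemic flavanone 7 by kinetic resolution (asymmetric transfer hydrogenation); 7 comes from 2'-hydroxychalcone 6 by oxa-Michael closure of the upper ring C.
4. Key C–C bond: the C2–C3 bond of the upper unit, made by an intermolecular Claisen–Schmidt aldol condensation of ring A ketone 3 with ring B aldehyde 4.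
5. Ring order: rings A and B are bought as arenes, the upper ring C is closed in step 3, the lower ring C is already present in epigallocatechin.

Assumption: (−)-epigallocatechin (natural 2R,3R form from green tea) and 3,4-bis(benzyloxy)benzaldehyde are bought as such.

**Step 1**
Reactants: 1 2,4-dihydroxyacetophenone; 2 benzyl bromide
Product: 3 1-[4-(benzyloxy)-2-hydroxyphenyl]ethan-1-one
Conditions: BnBr (1.05 equiv), K2CO3 (1.2 equiv), acetone, reflux, 6 h
Reagents that add atoms: benzyl bromide (2), BrCc1ccccc1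
Why: Williamson ether synthesis; the 2-OH is hydrogen-bonded to the ketone and much less reactive, so only the 4-OH is benzylated, and no stereocentre is involved.

**Step 2**
Reactants: 3 1-[4-(benzyloxy)-2-hydroxyphenyl]ethan-1-one; 4 3,4-bis(benzyloxy)benzaldehyde
Product: 6 (E)-1-[4-(benzyloxy)-2-hydroxyphenyl]-3-[3,4-bis(benzyloxy)phenyl]prop-2-en-1-one, via aldol adduct 5 (not isolated)
Conditions: KOH (50% aq., 8 equiv), EtOH/THF, rt, 36 h; then 1 M HCl
Reagents that add atoms: none
Why: Claisen–Schmidt (crossed aldol) condensation, in which the methyl ketone enolate of 3 adds to the non-enolisable aldehyde 4 and the aldol 5 dehydrates (E1cB) to the conjugated E-chalcone, joining ring A to ring B through the future C2–C3 bond; no stereocentre remains.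

**Step 3**
Reactants: 6 the 2'-hydroxychalcone
Product: 7 racemic 7-(benzyloxy)-2-[3,4-bis(benzyloxy)phenyl]chroman-4-one
Conditions: NaOAc (5 equiv), EtOH, reflux, 24 h; unreacted 6 recycled
Reagents that add atoms: none
Why: Intramolecular oxa-Michael addition of the 2'-phenoxide to the enone closes ring C; the closure is reversible, so C2 is formed racemic at this stage.

**Step 4**
Reactants: 7 racemic flavanone
Product: 8 (2S,4S)-7-(benzyloxy)-2-[3,4-bis(benzyloxy)phenyl]chroman-4-ol (2,4-cis)
Conditions: RuCl[(S,S)-TsDPEN](p-cymene) (1 mol%), HCO2H/Et3N (1:1), EtOAc, 30 °C, stopped at ca. 48% conversion; chromatography separates 8 from unreacted ketone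
Reagents that add atoms: none
Why: Kinetic resolution by Noyori-type asymmetric transfer hydrogenation, in which the (S,S)-catalyst delivers hydride to the carbonyl face that gives the 4S alcohol, which in the 2S ketone is also the open face anti to the C2 aryl group, so (2S)-7 is reduced fast to cis-(2S,4S)-8 while the 2R ketone is left behind (it is racemised under step 3 conditions and recycled), the enantiomeric purity of 8 being checked by chiral HPLC.

**Step 5**
Reactants: 9 (−)-epigallocatechin; 2 benzyl bromide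
Product: 10 (2R,3R)-5,7-bis(benzyloxy)-2-[3,4,5-tris(benzyloxy)phenyl]chroman-3-ol (penta-O-benzyl-epigallocatechin)
Conditions: BnBr (5.5 equiv), K2CO3 (6 equiv), degassed DMF, N2, 0 °C → rt, 16 h
Reagents that add atoms: benzyl bromide (2), BrCc1ccccc1
Why: Williamson etherification with a carbonate base alkylates the five phenols but not the secondary 3-OH, and the cold, oxygen-free conditions leave the 2R,3R stereocentres of the natural product untouched.

**Step 6**
Reactants: 8 (2S,4S)-flavan-4-ol; 10 penta-O-benzyl-epigallocatechin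
Product: 12 octa-O-benzyl ether of the target (upper unit 2S,4R; lower unit 2R,3R; 4→8 linked), via C4 benzylic cation 11 (not isolated)
Conditions: 10 (3 equiv), BF3·OEt2 (0.3 equiv), 4 Å MS, CH2Cl2, −40 → 0 °C; Et3N quench; excess 10 recovered
Reagents that add atoms: none
Why: SN1-type Friedel–Crafts alkylation in which BF3 ionises the C4–OH of 8 to cation 11 (stabilised by O1 and the para 7-benzyloxy group), which is attacked by C8 of 10, the most nucleophilic position of its phloroglucinol-type ring A, pseudo-axially from the face anti to the C2 aryl group, so the new C4 stereocentre is set 2,4-trans (4R) by substrate control while C2 and the stereocentres of 10 are untouched.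

**Step 7**
Reactants: 12 octa-O-benzyl ether
Product: 13 target, (2S)-7,3',4'-trihydroxyflavan-(4β→8)-(−)-epigallocatechin
Conditions: H2 (1 atm), 20% Pd(OH)2 on carbon, THF/MeOH/H2O (20:1:1), rt, 3 h; filtration, Sephadex LH-20 (MeOH), freeze-drying
Reagents that add atoms: none
Why: Catalytic hydrogenolysis cleaves the eight O-benzyl ethers under neutral conditions that leave the diarylmethine C4–C8 bond, the ring C ethers and all four stereocentres intact.

**Compound list**
1 | 2,4-dihydroxyacetophenone | CC(=O)c1ccc(O)cc1O | starting material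
2 | benzyl bromide | BrCc1ccccc1 | starting material
3 | 1-[4-(benzyloxy)-2-hydroxyphenyl]ethan-1-one | CC(=O)c1ccc(OCc2ccccc2)cc1O | intermediate
4 | 3,4-bis(benzyloxy)benzaldehyde | O=Cc1ccc(OCc2ccccc2)c(OCc2ccccc2)c1 | starting material
5 | racemic 1-[4-(benzyloxy)-2-hydroxyphenyl]-3-[3,4-bis(benzyloxy)phenyl]-3-hydroxypropan-1-one (aldol adduct, not isolated) | O=C(CC(O)c1ccc(OCc2ccccc2)c(OCc2ccccc2)c1)c1ccc(OCc2ccccc2)cc1O | intermediate
6 | (E)-1-[4-(benzyloxy)-2-hydroxyphenyl]-3-[3,4-bis(benzyloxy)phenyl]prop-2-en-1-one | O=C(/C=C/c1ccc(OCc2ccccc2)c(OCc2ccccc2)c1)c1ccc(OCc2ccccc2)cc1O | intermediate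
7 | racemic 7-(benzyloxy)-2-[3,4-bis(benzyloxy)phenyl]chroman-4-one | O=C1CC(c2ccc(OCc3ccccc3)c(OCc3ccccc3)c2)Oc2cc(OCc3ccccc3)ccc12 | intermediate
8 | (2S,4S)-7-(benzyloxy)-2-[3,4-bis(benzyloxy)phenyl]chroman-4-ol | O[C@H]1C[C@@H](c2ccc(OCc3ccccc3)c(OCc3ccccc3)c2)Oc2cc(OCc3ccccc3)ccc12 | intermediate
9 | (−)-epigallocatechin, (2R,3R) | O[C@@H]1Cc2c(O)cc(O)cc2O[C@@H]1c1cc(O)c(O)c(O)c1 | starting material
10 | (2R,3R)-5,7-bis(benzyloxy)-2-[3,4,5-tris(benzyloxy)phenyl]chroman-3-ol | O[C@@H]1Cc2c(OCc3ccccc3)cc(OCc3ccccc3)cc2O[C@@H]1c1cc(OCc2ccccc2)c(OCc2ccccc2)c(OCc2ccccc2)c1 | intermediate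
11 | (2S)-7-(benzyloxy)-2-[3,4-bis(benzyloxy)phenyl]chroman-4-ylium cation (not isolated) | [CH+]1C[C@@H](c2ccc(OCc3ccccc3)c(OCc3ccccc3)c2)Oc2cc(OCc3ccccc3)ccc12 | intermediate
12 | octa-O-benzyl ether of the target: upper (2S,4R)-7-(benzyloxy)-2-[3,4-bis(benzyloxy)phenyl]chroman-4-yl unit bonded to C8 of (2R,3R)-5,7-bis(benzyloxy)-2-[3,4,5-tris(benzyloxy)phenyl]chroman-3-ol | O(Cc1ccccc1)c1ccc2c(c1)O[C@H](c1ccc(OCc3ccccc3)c(OCc3ccccc3)c1)C[C@H]2c1c(OCc3ccccc3)cc(OCc3ccccc3)c2c1O[C@H](c1cc(OCc3ccccc3)c(OCc3ccccc3)c(OCc3ccccc3)c1)[C@H](O)C2 | intermediate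
13 | (2S)-7,3',4'-trihydroxyflavan-(4β→8)-(−)-epigallocatechin; upper unit 2S,4R (2,4-trans), lower unit 2R,3R | Oc1ccc2c(c1)O[C@H](c1ccc(O)c(O)c1)C[C@H]2c1c(O)cc(O)c2c1O[C@H](c1cc(O)c(O)c(O)c1)[C@H](O)C2 | target

**Step count and risks**
Total steps: 7. Longest linear sequence: 6 steps (1 → 2 → 3 → 4 → 6 → 7); step 5 is the side branch.

The three steps most likely to fail are 6, 5 and 4.

The coupling (step 6) is the most exposed. The cation can lose a proton to the flav-3-ene, attack another molecule of 8, or give some of the 2,4-cis epimer, and acid is present throughout. The fallback sets out from 8 and comes back at 12. Compound 8 is treated with phenylmethanethiol and a catalytic amount of BF3·OEt2 in CH2Cl2 at −20 °C, which traps the cation cleanly as (2S)-7-(benzyloxy)-4-(benzylsulfanyl)-2-[3,4-bis(benzyloxy)phenyl]chromane F1 (C4 epimers, both usable). This stable sulfide and 10 (2–3 equiv) are then joined with AgBF4 in THF at 0 °C. The thiophilic activation releases the cation slowly under essentially neutral conditions and gives 12.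

The benzylation of epigallocatechin (step 5) can suffer from air oxidation of the pyrogallol phenoxides, C-benzylation and C2 epimerisation. The fallback sets out from 9 and comes back at 13. Compound 9 is peracetylated (Ac2O, pyridine, rt) to epigallocatechin hexaacetate F2. F2 is then treated with NaH and benzyl chloride in DMF containing a measured amount of water at 0 °C → rt. The acetates are cleaved one at a time and each oxide is benzylated at once, so no free polyphenoxide builds up, and the product is hexa-O-benzyl-epigallocatechin F3. F3 takes the place of 10 in the step 6 coupling with 8 and gives the nona-O-benzyl dimer F4. Hydrogenolysis under the step 7 conditions then gives 13.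

The kinetic resolution (step 4) depends on a high selectivity factor for this electron-rich ketone, because the alcohol is harvested just below half conversion. The fallback sets out from 7 and comes back at 8. The enantiomeric catalyst RuCl[(R,R)-TsDPEN](p-cymene) is used and the reduction is run past half conversion (55–60%), so that the slow-reacting ketone, (2S)-7-(benzyloxy)-2-[3,4-bis(benzyloxy)phenyl]chroman-4-one F5, is recovered in very high enantiomeric purity whatever the selectivity factor. The fast-reacting enantiomer ends up as (2R,4R)-7-(benzyloxy)-2-[3,4-bis(benzyloxy)phenyl]chroman-4-ol F6 and is separated off. F5 is then reduced with NaBH4 in MeOH/THF at 0 °C (hydride anti to the C2 aryl group) to the cis alcohol 8.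

**Further compounds**
F1 | step 6 | (2S)-7-(benzyloxy)-4-(benzylsulfanyl)-2-[3,4-bis(benzyloxy)phenyl]chromane (C4 epimer mixture) | S(Cc1ccccc1)C1C[C@@H](c2ccc(OCc3ccccc3)c(OCc3ccccc3)c2)Oc2cc(OCc3ccccc3)ccc12
F2 | step 5 | (2R,3R)-epigallocatechin hexaacetate | CC(=O)O[C@@H]1Cc2c(OC(C)=O)cc(OC(C)=O)cc2O[C@@H]1c1cc(OC(C)=O)c(OC(C)=O)c(OC(C)=O)c1
F3 | step 5 | (2R,3R)-3,5,7-tris(benzyloxy)-2-[3,4,5-tris(benzyloxy)phenyl]chromane (hexa-O-benzyl-epigallocatechin) | O(Cc1ccccc1)[C@@H]1Cc2c(OCc3ccccc3)cc(OCc3ccccc3)cc2O[C@@H]1c1cc(OCc2ccccc2)c(OCc2ccccc2)c(OCc2ccccc2)c1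
F4 | step 5 | nona-O-benzyl ether of the target (12 with the lower 3-OH also benzylated; upper 2S,4R, lower 2R,3R) | O(Cc1ccccc1)c1ccc2c(c1)O[C@H](c1ccc(OCc3ccccc3)c(OCc3ccccc3)c1)C[C@H]2c1c(OCc3ccccc3)cc(OCc3ccccc3)c2c1O[C@H](c1cc(OCc3ccccc3)c(OCc3ccccc3)c(OCc3ccccc3)c1)[C@H](OCc1ccccc1)C2
F5 | step 4 | (2S)-7-(benzyloxy)-2-[3,4-bis(benzyloxy)phenyl]chroman-4-one | O=C1C[C@@H](c2ccc(OCc3ccccc3)c(OCc3ccccc3)c2)Oc2cc(OCc3ccccc3)ccc12
F6 | step 4 | (2R,4R)-7-(benzyloxy)-2-[3,4-bis(benzyloxy)phenyl]chroman-4-ol | O[C@@H]1C[C@H](c2ccc(OCc3ccccc3)c(OCc3ccccc3)c2)Oc2cc(OCc3ccccc3)ccc12
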